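## Structural features

The target is a trans-fused eremophilane decalin (rings A and B share C5–C10) whose equatorial 3α-oxygen is esterified by (2Z,4R)-4-angeloyloxyhex-2-enoic acid. Seven ring stereocentres are contiguous: 3α-O, 4β-Me, the quaternary 5β-Me, 10α-H, 9α-OH (equatorial), 8α-OH (axial) and the 7α (equatorial) isopropenyl group. The side chain adds C4′ (R) and two Z alkenes. The fragile groups are the two Z-unsaturated esters (angelate to tiglate, Z-enoate to E-enoate, or butenolide if O4′ is ever free beside the Z-enoate), the cis-diol and the isopropenyl alkene. That alkene rules out hydrogenation, hydroboration and osmylation on the core and slips into conjugation once C8 is a ketone. The real difficulty is the vicinal C4/C5 pair (cis-dimethyl, one centre quaternary). The axial C14 methyl also shields the β face of C3 and C9, so small hydrides would give the axial (wrong) alcohols at both carbons. The key step exploits the fact that quaternary C5 is flanked by C4 and C10, each of which has an oxygen-bearing neighbour (C3 and C9). Tying the C3 oxygen to C9 of ring B makes C4=C3–O–C9–C10=C5 an allyl vinyl ether, and a [3,3] shift then forms C4–C5, closes ring A as the C3 ketone and transfers the C9–O configuration to C5.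

## Logic of the disconnections

31 ⇒ 30 ⇒ 24 + 29. The diol is masked as the acetal of 30 and the side-chain C2′=C3′ bond is cut. Cutting here, not at the ester oxygen, means that no Z-enoic acid has to be activated and O4′ is never free next to a Z-enoate. The gain is convergence: the core arrives as a phosphonate, the chain as a four-carbon aldehyde. The forward olefination must be Z-selective and must not epimerise the α-acyloxy aldehyde.

24 ⇒ 22 + 23. The O3–C1′ ester bond is cut. O3 is the only free hydroxyl of 22, so the acylation needs no selectivity. The forward step only has to acylate a flanked equatorial alcohol.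

29 ⇒ 28 ⇒ 26 + 27, and 26 ⇒ 25. The aldehyde carbon is traced back to a vinyl group (C=C cleavage), the angelate C–O bond is cut, and the vinyl carbon is removed to reach a chiral-pool terminal epoxide. The cleavage must spare the angelate alkene, and the acylation must not isomerise it.

22 ⇒ 21 ⇒ 19. The acetal is removed and the C8–H bond is cut, leading to the C8 ketone. An axial alcohol between two equatorial neighbours is what a bulky hydride delivers. The forward reduction must proceed by equatorial attack.

19 ⇒ 18. The C9–O bond is cut (enol ether oxidation). The 9α oxygen lies on the face opposite C14, the face an electrophile prefers, whereas hydride reduction of a C9 ketone would be expected to give the 9β epimer. The oxidant must prefer the enol ether to the isopropenyl group.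

18 ⇒ 16. The C10–H and C3–H bonds (and both O–Si bonds) are cut. Both centres are set by electron-transfer reduction, which gives the trans ring fusion and the equatorial 3α oxygen under product-stability control. The same operation delivers the C8 enolate regiospecifically. The enolate must survive the proton donor, and C4 must already be correct.

16 ⇒ 15. The C8=O bond is removed (allylic oxidation). C8 is the methylene at the CH terminus of the only trisubstituted alkene. The forward step needs site selectivity and must not move the isopropenyl double bond.

15 ⇒ 13 (key disconnection). The C4–C5 bond is cut and C9 is reconnected to the C3 oxygen. This removes ring A and the quaternary centre in one operation and replaces C5 by a carbinol centre that is easy to set. The forward shift must pass through a boat. A point needing correction: through that boat the Z enol ether places C15 on the α face first, so 15 is reached only after base equilibration at C4.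

13 ⇒ 11 + 12. The exocyclic C3=C4 bond is cut to the lactone carbonyl of 11 and a two-carbon carbenoid. The olefination must tolerate an allylic lactone and give an acid-sensitive enol ether intact.

11 ⇒ 10 ⇒ 9. The lactone O–C3 bond and then the C9–H bond are cut. The C9 carbinol is thus derived from an enone whose only stereocentre (C7) directs the hydride. The forward reduction must be 1,2 and cis to the isopropenyl group.

9 ⇒ 8 ⇒ 7. The C5–C14 bond is cut and the carbonyl is moved from C9 back to C5 (1,3-transposition). This leads to a carvone-type enone. The methyl nucleophile must ignore the ester.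

7 ⇒ 6 ⇒ 4 + 5. The C9=C10 unsaturation is removed and the C1–C2 bond is cut (conjugate addition). The addition itself supplies the enol ether needed for regiocontrolled dehydrogenation.

4 ⇒ 3 ⇒ 2 ⇒ 1. The ketone is traced to the allylic alcohol, this to the epoxide, and the epoxide to the ring alkene of 1. C7 of the target is the stereocentre of 1. The forward isomerisation must give the exocyclic alkene.

## Other disconnections considered

Alternative 1: The cut is C7–C8 in ring B, with the isopropenyl alkene shifted back to C7=C11. In the forward key step the unmasked aldehyde A1 would be attacked by the γ-carbon (C7) of its own Z-allylboronate through a closed six-membered boron–oxygen transition state, closing ring B to A2.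
- In favour: C7 and C8 are set together, and the cis OH/isopropenyl relation follows from the Z geometry. The isopropenyl group appears only at the end, so no oxidation has to discriminate against it; here the alternative is better than the chosen plan. After the key step only protecting-group work and the esterification remain, which is also better.
- Against: the stereochemical load moves to ring A. A1 needs C3, C4, quaternary C5, C10 and C9 set beforehand, including the cis C4/C5 methyls and the trans arms on C5/C10, with no internal relay. The α-alkoxy aldehyde is epimerisable at C9, and a Z-trisubstituted allylboronate must be made.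
- Comparison: the mechanism is as dependable as a sigmatropic shift. On structure, the chosen plan creates the quaternary centre in its key step by chirality transfer, whereas the alternative must import it. On step economy it would be longer before the key step and shorter after.

Alternative 2: The cuts are C3–C4 and C5–C10, opening both rings. In the forward key step Me2AlCl would activate the E-enal of A3, and its C4=C5 bond would add to the tethered E-diene through an endo transition state to give A4.
- In favour: both rings and C4, C5 and C10 are made in one step. The trans fusion is set directly, where the chosen plan needs a separate reduction. The cis C4/C5 relation follows stereospecifically from the enal geometry, where the chosen plan needs an equilibration. The diol is carried from the start. On these three points the alternative is better.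
- Against: the dienophile is a β,β-disubstituted enal that must form a quaternary centre, so it would be sluggish. The Lewis acid can also attack the acetonide, the diene or the isopropenyl group. Facial selectivity rests on the tether stereocentres. A4 has functionality in the wrong places: formyl must become methyl, and the C1=C2 alkene must be turned into a C3 oxygen, again in the presence of the isopropenyl group.
- Comparison: the mechanism is concerted and well understood, equal to the chosen plan. The skeleton is built faster, but the post-cycloaddition corrections would probably cancel the gain in steps.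

Alternative 3: The cut is C5–C6, with a temporary C3–C8 bond as the bridge of a bicyclo[2.2.2]octene. In the forward key step KH with 18-crown-6 would convert A5 into its alkoxide, which would undergo anionic oxy-Cope rearrangement to A6.
- In favour: A5 should be reachable in very few steps. The shift has a strong driving force and forms quaternary C5 stereospecifically. The C3=C4 alkene of A6 invites α-face hydroboration, which would set 3α-OH and 4β-Me together; on C3/C4 this is better than the chosen plan.
- Against: the ring fusion is cis, so C10 must be epimerised later through a C9 ketone. The C7 isopropenyl group is absent and must be introduced α to the C8 ketone with control of C7. C8 and C9 still need two stereoselective reductions. The sequence is racemic unless made asymmetric, whereas the chosen plan takes its absolute configuration from limonene.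
- Comparison: mechanistically equal. Structurally it solves C3/C4 better and C7/C10 worse. Step economy would be similar or poorer once the isopropenyl group and an asymmetric entry are counted.

Key step: step 11

Convention: bicyclic compounds carry eremophilane locants; β is the face of the C5 methyl (C14), α the opposite face.

## Route

Step 1
Reactants: 1 (S)-limonene
Product: 2 (4S)-limonene 1,2-oxide (cis/trans mixture)
Conditions: mCPBA, NaHCO3, CH2Cl2, 0 °C
Reagents that add atoms: mCPBA (3-chloroperoxybenzoic acid), OOC(=O)c1cccc(Cl)c1
Why: Prilezhaev epoxidation; the peracid prefers the trisubstituted ring alkene to the 1,1-disubstituted isopropenyl group, and the epoxide configuration is irrelevant because both carbons lose it later.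

Step 2
Reactants: 2 (4S)-limonene 1,2-oxide
Product: 3 (5S)-2-methylidene-5-(prop-1-en-2-yl)cyclohexan-1-ol (mixture of C1 epimers)
Conditions: Et2AlCl, lithium 2,2,6,6-tetramethylpiperidide, toluene, 0 °C
Reagents that add atoms: none
Why: Epoxide-to-allylic-alcohol isomerisation by a bulky aluminium amide; aluminium binds the oxirane oxygen and the amide removes a syn proton from the least hindered β position (the methyl group), giving the exocyclic methylene alcohol, not the endocyclic isomer.

Step 3
Reactants: 3 (5S)-2-methylidene-5-(prop-1-en-2-yl)cyclohexan-1-ol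
Product: 4 (5S)-2-methylidene-5-(prop-1-en-2-yl)cyclohexan-1-one
Conditions: MnO2, CH2Cl2, 25 °C
Reagents that add atoms: none
Why: Allylic alcohol oxidation under neutral conditions, which should prevent migration of the exocyclic double bond into the ring; the dimerisation-prone α-methylene ketone is to be used at once in solution.

Step 4
Reactants: 4 (5S)-2-methylidene-5-(prop-1-en-2-yl)cyclohexan-1-one, 5 1-(tert-butyldimethylsilyloxy)-1-methoxyethene
Product: 6 methyl 3-[(4S)-2-(tert-butyldimethylsilyloxy)-4-(prop-1-en-2-yl)cyclohex-1-en-1-yl]propanoate
Conditions: TBSOTf (5 mol%), CH2Cl2, −78 °C; then Et3N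
Reagents that add atoms: none
Why: Mukaiyama–Michael addition; the silyl ketene acetal adds to the unhindered exocyclic β-carbon with silyl transfer, forming C1–C2 and delivering the enol ether regiospecifically on the substituted side.

Step 5
Reactants: 6 methyl 3-[(4S)-2-(tert-butyldimethylsilyloxy)-4-(prop-1-en-2-yl)cyclohex-1-en-1-yl]propanoate
Product: 7 methyl 3-[(4S)-6-oxo-4-(prop-1-en-2-yl)cyclohex-1-en-1-yl]propanoate
Conditions: Pd(OAc)2 (1.1 equiv), MeCN, 40 °C
Reagents that add atoms: none
Why: Saegusa–Ito dehydrogenation; the divalent palladium enolate at the substituted α-carbon undergoes β-hydride elimination toward the ring CH2 and should give the endocyclic 2-alkyl enone, a carvone homologue, with regiochemistry fixed by the enol ether of step 4.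

Step 6
Reactants: 7 methyl 3-[(4S)-6-oxo-4-(prop-1-en-2-yl)cyclohex-1-en-1-yl]propanoate
Product: 8 methyl 3-[(4S)-6-hydroxy-6-methyl-4-(prop-1-en-2-yl)cyclohex-1-en-1-yl]propanoate (mixture of C6 epimers)
Conditions: MeLi, CeCl3, THF, −78 °C; AcOH, −78 °C
Reagents that add atoms: methyllithium, [Li]C
Why: 1,2-addition of a weakly basic organocerium reagent to the enone carbonyl; at −78 °C the methyl ester should not react, and the cold acidic quench should prevent lactonisation of the tertiary alkoxide. The new carbinol centre is destroyed in step 7.

Step 7
Reactants: 8 methyl 3-[(4S)-6-hydroxy-6-methyl-4-(prop-1-en-2-yl)cyclohex-1-en-1-yl]propanoate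
Product: 9 methyl 3-[(4R)-2-methyl-6-oxo-4-(prop-1-en-2-yl)cyclohex-1-en-1-yl]propanoate
Conditions: pyridinium chlorochromate (C5H5NH)[CrO3Cl], Celite, CH2Cl2, 25 °C
Reagents that add atoms: pyridinium chlorochromate, [O-][Cr](=O)(=O)Cl.c1cc[nH+]cc1
Why: Oxidative 1,3-transposition of a tertiary allylic alcohol (Dauben type); chromate ester formation, [3,3] shift and oxidation should give the 3-methyl enone with oxygen moved to the future C9.

Step 8
Reactants: 9 methyl 3-[(4R)-2-methyl-6-oxo-4-(prop-1-en-2-yl)cyclohex-1-en-1-yl]propanoate
Product: 10 methyl 3-[(4R,6R)-6-hydroxy-2-methyl-4-(prop-1-en-2-yl)cyclohex-1-en-1-yl]propanoate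
Conditions: NaBH4, CeCl3·7H2O, MeOH, −78 °C
Reagents that add atoms: none
Why: Luche reduction; 1,2-hydride delivery by axial attack on the half-chair with the isopropenyl group equatorial should give the allylic alcohol cis to that group (the carvone to cis-carveol pattern), which sets C9 with oxygen α.

Step 9
Reactants: 10 methyl 3-[(4R,6R)-6-hydroxy-2-methyl-4-(prop-1-en-2-yl)cyclohex-1-en-1-yl]propanoate
Product: 11 (7R,8aR)-5-methyl-7-(prop-1-en-2-yl)-3,4,6,7,8,8a-hexahydro-2H-chromen-2-one
Conditions: pyridinium p-toluenesulfonate (cat.), toluene, 60 °C, 4 Å molecular sieves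
Reagents that add atoms: none
Why: Acid-catalysed intramolecular transesterification (lactonisation) to the six-membered lactone, driven by removal of methanol; the weak pyridinium acid should not ionise the allylic C–O bond, so C9 is kept.

Step 10
Reactants: 11 (7R,8aR)-5-methyl-7-(prop-1-en-2-yl)-3,4,6,7,8,8a-hexahydro-2H-chromen-2-one, 12 1,1-dibromoethane
Product: 13 (2Z,7R,8aR)-2-ethylidene-5-methyl-7-(prop-1-en-2-yl)-3,4,6,7,8,8a-hexahydro-2H-chromene
Conditions: TiCl4, Zn, PbCl2 (cat.), TMEDA, THF, 0 to 25 °C; aq. K2CO3; basic Al2O3
Reagents that add atoms: none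
Why: Takai–Utimoto alkylidenation of the lactone carbonyl by the gem-dizinc/titanium reagent; this olefination places the new alkyl group cis to the ring oxygen (Z), and the basic work-up should preserve the acid-labile exocyclic enol ether.

Step 11
Reactants: 13 (2Z,7R,8aR)-2-ethylidene-5-methyl-7-(prop-1-en-2-yl)-3,4,6,7,8,8a-hexahydro-2H-chromene
Product: 15 eremophila-9,11-dien-3-one bearing 4β-methyl, 5β-methyl, 7α-isopropenyl, via 4α-methyl epimer 14 (not isolated)
Conditions: xylenes, Et3N (trace), base-washed sealed tube, 170 °C; then NaOMe (cat.), MeOH, 25 °C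
Reagents that add atoms: none
Why: Thermal [3,3] sigmatropic (Claisen) rearrangement of the cyclic allyl vinyl ether C4=C3–O–C9–C10=C5; the closest known type is the carbocyclising Claisen rearrangement of 2-alkylidene tetrahydropyrans made by lactone alkylidenation. Because the C1–C2 tether links C3 to C10 across the six-centre array, only a boat (bicyclo[2.2.2]octane-like) transition state is possible; ring A closes as a six-membered carbocycle by bonding the two exocyclic termini C4 and C5 while the pyran opens at C9–O. C5 is controlled by the C9 carbinol centre: the shift is suprafacial on the allyl part, so C4 arrives on the α face that oxygen leaves and the C14 methyl stays β, whatever the steric bias of ring B. C4 is controlled first by the enol ether geometry: in the boat the Z methyl (cis to the ring oxygen) lies on the O–C9 side, eclipses C6 and is carried to the α face, so the primary product is epimer 14. Methoxide then equilibrates C4 through the C3 enolate; 15, with the equatorial methyl cis to C14, is expected in at least comparable amount, but its preference should be small while C10 is trigonal, so recovered 14 is to be resubmitted to the base. The step needs the exocyclic enol ether to rearrange before acid traces move its double bond into the ring, which the amine and base-washed glass should secure, and carbonyl formation makes the shift irreversible.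

Step 12
Reactants: 15 eremophila-9,11-dien-3-one bearing 4β-methyl, 5β-methyl, 7α-isopropenyl
Product: 16 eremophila-9,11-diene-3,8-dione (4β-Me, 5β-Me, 7α-isopropenyl)
Conditions: Rh2(C6H10NO)4 (dirhodium tetrakis(caprolactamate), 1 mol%), t-BuOOH (70% in water), 1,2-dichloroethane, 40 °C
Reagents that add atoms: tert-butyl hydroperoxide, CC(C)(C)OO
Why: Radical allylic C–H oxidation by tert-butylperoxyl radicals; hydrogen abstraction at C8 gives the allyl radical with a tertiary C10 terminus, which is trapped at the less hindered C8 and collapses to the enone, the pattern of Δ5-steroid 7-oxidation and of the valencene-to-nootkatone oxidation. C1 and the isopropenyl group should react more slowly; no stereocentre is formed.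

Step 13
Reactants: 16 eremophila-9,11-diene-3,8-dione (4β-Me, 5β-Me, 7α-isopropenyl)
Product: 18 3α,8-bis(trimethylsilyloxy)-10αH-eremophila-8,11-diene (4β-Me, 5β-Me, 7α-isopropenyl), via dilithium alkoxide enolate 17 (not isolated)
Conditions: Li, NH3/THF, t-BuOH (3 equiv), −78 °C; isoprene; then Me3SiCl, Et3N, THF, −78 to 0 °C
Reagents that add atoms: chlorotrimethylsilane, C[Si](C)(C)Cl
Why: Dissolving-metal reduction with enolate trapping (reductive silylation); the enone takes two electrons and C10 is protonated axially on the α face, opposite C14, giving the trans fusion and the regiodefined C8–C9 enolate, which tert-butanol should not protonate. The saturated C3 ketone is reduced in the same medium under thermodynamic control to the equatorial 3α alkoxide, whereas a small hydride would be expected to attack from the α face and give the axial alcohol. Silylation fixes both oxygens, and isolated alkenes are inert.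

Step 14
Reactants: 18 3α,8-bis(trimethylsilyloxy)-10αH-eremophila-8,11-diene
Product: 19 3α,9α-bis(trimethylsilyloxy)-10αH-eremophil-11-en-8-one (4β-Me, 5β-Me, 7α-isopropenyl)
Conditions: mCPBA, NaHCO3, CH2Cl2, −20 °C
Reagents that add atoms: mCPBA (3-chloroperoxybenzoic acid), OOC(=O)c1cccc(Cl)c1
Why: Rubottom oxidation; the electron-rich silyl enol ether should be epoxidised far faster than the isopropenyl group, and from the α face because the axial C14 methyl covers the β face of C9 (as in peracid attack on 5α-Δ6 steroids). Opening of the silyloxy epoxide with silyl migration gives the equatorial 9α-silyloxy ketone.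

Step 15
Reactants: 19 3α,9α-bis(trimethylsilyloxy)-10αH-eremophil-11-en-8-one
Product: 21 10αH-eremophil-11-ene-3α,8α,9α-triol (4β-Me, 5β-Me, 7α-isopropenyl), via bis(trimethylsilyl) ether 20 (not isolated)
Conditions: LiBH(s-Bu)3, THF, −78 °C; NaOH, H2O2, 0 °C; then HCl, MeOH, 0 °C
Reagents that add atoms: none
Why: Ketone reduction by a bulky trialkylborohydride; equatorial attack on C8 from the β side should give the axial 8α alcohol, cis to O9 and to the isopropenyl group. The oxidative work-up removes the borane and acidic methanol cleaves both trimethylsilyl ethers.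

Step 16
Reactants: 21 10αH-eremophil-11-ene-3α,8α,9α-triol
Product: 22 8α,9α-O-isopropylidene-10αH-eremophil-11-ene-3α,8α,9α-triol (free 3α-OH)
Conditions: 2,2-dimethoxypropane, pyridinium p-toluenesulfonate (cat.), acetone, 25 °C
Reagents that add atoms: 2,2-dimethoxypropane, COC(C)(C)OC
Why: Acetonide formation by transketalisation; only the cis-8,9-diol can close a five-membered dioxolane, so the 3α-hydroxyl stays free.

Step 17
Reactants: 22 8α,9α-O-isopropylidene-10αH-eremophil-11-ene-3α,8α,9α-triol, 23 2-(diphenoxyphosphoryl)acetic acid
Product: 24 3α-O-[2-(diphenoxyphosphoryl)acetyl]-8α,9α-O-isopropylidene-10αH-eremophil-11-ene-3α,8α,9α-triol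
Conditions: DCC, DMAP (cat.), CH2Cl2, 0 to 25 °C
Reagents that add atoms: none
Why: Steglich esterification of the equatorial secondary alcohol; no stereocentre is touched and the acid carries no alkene that could isomerise.

Step 18
Reactants: 25 (R)-2-ethyloxirane
Product: 26 (R)-pent-1-en-3-ol
Conditions: Me3S+ I−, n-BuLi, THF, −10 to 25 °C
Reagents that add atoms: trimethylsulfonium iodide, C[S+](C)C.[I-]
Why: One-carbon homologation of a terminal epoxide to an allylic alcohol with excess dimethylsulfonium methylide (ylide opening at the CH2 terminus, then ylide-mediated elimination of dimethyl sulfide); the carbinol C–O bond is not involved, so the R configuration is kept.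

Step 19
Reactants: 26 (R)-pent-1-en-3-ol, 27 angelic acid [(2Z)-2-methylbut-2-enoic acid]
Product: 28 (3R)-pent-1-en-3-yl (2Z)-2-methylbut-2-enoate
Conditions: 2,4,6-trichlorobenzoyl chloride, Et3N, toluene, 25 °C; then 26, 75 °C
Reagents that add atoms: none
Why: Yamaguchi esterification through the mixed anhydride without a nucleophilic catalyst, the conditions under which angelates form without Z-to-E drift to the tiglate; the carbinol configuration is retained because the acyl–oxygen bond is the one formed.

Step 20
Reactants: 28 (3R)-pent-1-en-3-yl (2Z)-2-methylbut-2-enoate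
Product: 29 (2R)-1-oxobutan-2-yl (2Z)-2-methylbut-2-enoate
Conditions: K2OsO4·2H2O (2 mol%), NaIO4, 2,6-lutidine, dioxane/H2O, 25 °C
Reagents that add atoms: sodium periodate, [Na+].[O-]I(=O)(=O)=O
Why: Lemieux–Johnson oxidative cleavage; osmylation should prefer the monosubstituted terminal alkene to the conjugated trisubstituted angelate alkene, and periodate cleaves the diol to the α-acyloxy aldehyde. The buffered medium should preserve the α-stereocentre.

Step 21
Reactants: 24 3α-O-[2-(diphenoxyphosphoryl)acetyl]-8α,9α-O-isopropylidene-10αH-eremophil-11-ene-3α,8α,9α-triol, 29 (2R)-1-oxobutan-2-yl (2Z)-2-methylbut-2-enoate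
Product: 30 8α,9α-O-isopropylidene derivative of the target [3α-O-(2Z,4R)-4-angeloyloxyhex-2-enoyl ester]
Conditions: NaH, THF, 0 °C; then 29, −78 to −40 °C
Reagents that add atoms: none
Why: Z-selective Horner–Wadsworth–Emmons olefination with a diaryl phosphonoacetate (Ando variant); the aryloxy groups make oxaphosphetane collapse fast, so the kinetic cis adduct should give the Z-enoate. The stabilised anion at low temperature should not epimerise the α-acyloxy aldehyde, whose centre becomes C4′.

Step 22
Reactants: 30 8α,9α-O-isopropylidene derivative of the target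
Product: 31 target, 8α,9α-dihydroxy-10αH-eremophil-11-en-3α-yl (2Z,4R)-4-[(2Z)-2-methylbut-2-enoyloxy]hex-2-enoate (4β-Me, 5β-Me, 7α-isopropenyl)
Conditions: AcOH/H2O (4:1), 40 °C
Reagents that add atoms: none
Why: Acid-catalysed acetal hydrolysis; the cis-fused dioxolane should cleave under conditions that leave both esters, the Z alkenes and the isopropenyl group untouched.

## Compound list

1 | (S)-limonene | CC1=CC[C@H](CC1)C(C)=C | starting material
2 | (4S)-limonene 1,2-oxide (cis/trans mixture) | CC12OC1C[C@H](CC2)C(C)=C | intermediate
3 | (5S)-2-methylidene-5-(prop-1-en-2-yl)cyclohexan-1-ol (C1 epimers) | C=C1C(O)C[C@H](CC1)C(C)=C | intermediate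
4 | (5S)-2-methylidene-5-(prop-1-en-2-yl)cyclohexan-1-one | C=C1C(=O)C[C@H](CC1)C(C)=C | intermediate
5 | 1-(tert-butyldimethylsilyloxy)-1-methoxyethene | C=C(OC)O[Si](C)(C)C(C)(C)C | starting material
6 | methyl 3-[(4S)-2-(tert-butyldimethylsilyloxy)-4-(prop-1-en-2-yl)cyclohex-1-en-1-yl]propanoate | COC(=O)CCC1=C(O[Si](C)(C)C(C)(C)C)C[C@H](CC1)C(C)=C | intermediate
7 | methyl 3-[(4S)-6-oxo-4-(prop-1-en-2-yl)cyclohex-1-en-1-yl]propanoate | COC(=O)CCC1=CC[C@@H](CC1=O)C(C)=C | intermediate
8 | methyl 3-[(4S)-6-hydroxy-6-methyl-4-(prop-1-en-2-yl)cyclohex-1-en-1-yl]propanoate (C6 epimers) | COC(=O)CCC1=CC[C@@H](CC1(C)O)C(C)=C | intermediate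
9 | methyl 3-[(4R)-2-methyl-6-oxo-4-(prop-1-en-2-yl)cyclohex-1-en-1-yl]propanoate | COC(=O)CCC1=C(C)C[C@H](CC1=O)C(C)=C | intermediate
10 | methyl 3-[(4R,6R)-6-hydroxy-2-methyl-4-(prop-1-en-2-yl)cyclohex-1-en-1-yl]propanoate | COC(=O)CCC1=C(C)C[C@@H](C(C)=C)C[C@H]1O | intermediate
11 | (7R,8aR)-5-methyl-7-(prop-1-en-2-yl)-3,4,6,7,8,8a-hexahydro-2H-chromen-2-one | O=C1CCC2=C(C)C[C@@H](C(C)=C)C[C@H]2O1 | intermediate
12 | 1,1-dibromoethane | CC(Br)Br | starting material
13 | (2Z,7R,8aR)-2-ethylidene-5-methyl-7-(prop-1-en-2-yl)-3,4,6,7,8,8a-hexahydro-2H-chromene | C/C=C1/CCC2=C(C)C[C@@H](C(C)=C)C[C@H]2O1 | intermediate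
14 | eremophila-9,11-dien-3-one, 4α-Me, 5β-Me, 7α-isopropenyl (C4 epimer of 15) | C=C(C)[C@@H]1C[C@]2(C)[C@H](C)C(=O)CCC2=CC1 | intermediate
15 | eremophila-9,11-dien-3-one, 4β-Me, 5β-Me, 7α-isopropenyl | C=C(C)[C@@H]1C[C@]2(C)[C@@H](C)C(=O)CCC2=CC1 | intermediate
16 | eremophila-9,11-diene-3,8-dione, 4β-Me, 5β-Me, 7α-isopropenyl | C=C(C)[C@@H]1C[C@]2(C)[C@@H](C)C(=O)CCC2=CC1=O | intermediate
17 | dilithium 3α-alkoxide 8-enolate of 10αH-eremophila-8,11-diene-3α,8-diol | C=C(C)[C@@H]1C[C@]2(C)[C@@H](C)[C@H]([O-])CC[C@H]2C=C1[O-].[Li+].[Li+] | intermediate
18 | 3α,8-bis(trimethylsilyloxy)-10αH-eremophila-8,11-diene | C=C(C)[C@@H]1C[C@]2(C)[C@@H](C)[C@H](O[Si](C)(C)C)CC[C@H]2C=C1O[Si](C)(C)C | intermediate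
19 | 3α,9α-bis(trimethylsilyloxy)-10αH-eremophil-11-en-8-one | C=C(C)[C@@H]1C[C@]2(C)[C@@H](C)[C@H](O[Si](C)(C)C)CC[C@H]2[C@H](O[Si](C)(C)C)C1=O | intermediate
20 | 3α,9α-bis(trimethylsilyloxy)-10αH-eremophil-11-en-8α-ol | C=C(C)[C@@H]1C[C@]2(C)[C@@H](C)[C@H](O[Si](C)(C)C)CC[C@H]2[C@H](O[Si](C)(C)C)[C@@H]1O | intermediate
21 | 10αH-eremophil-11-ene-3α,8α,9α-triol | C=C(C)[C@@H]1C[C@]2(C)[C@@H](C)[C@H](O)CC[C@H]2[C@H](O)[C@@H]1O | intermediate
22 | 8α,9α-O-isopropylidene-10αH-eremophil-11-ene-3α,8α,9α-triol | C=C(C)[C@@H]1C[C@]2(C)[C@@H](C)[C@H](O)CC[C@H]2[C@@H]3OC(C)(C)O[C@H]13 | intermediate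
23 | 2-(diphenoxyphosphoryl)acetic acid | OC(=O)CP(=O)(Oc1ccccc1)Oc1ccccc1 | starting material
24 | 3α-O-[2-(diphenoxyphosphoryl)acetyl] derivative of 22 | C=C(C)[C@@H]1C[C@]2(C)[C@@H](C)[C@H](OC(=O)CP(=O)(Oc3ccccc3)Oc3ccccc3)CC[C@H]2[C@@H]4OC(C)(C)O[C@H]14 | intermediate
25 | (R)-2-ethyloxirane | CC[C@@H]1CO1 | starting material
26 | (R)-pent-1-en-3-ol | CC[C@@H](O)C=C | intermediate
27 | angelic acid, (2Z)-2-methylbut-2-enoic acid | C/C=C(/C)C(=O)O | starting material
28 | (3R)-pent-1-en-3-yl (2Z)-2-methylbut-2-enoate | CC[C@@H](OC(=O)/C(C)=C\C)C=C | intermediate
29 | (2R)-1-oxobutan-2-yl (2Z)-2-methylbut-2-enoate | CC[C@@H](OC(=O)/C(C)=C\C)C=O | intermediate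
30 | 8α,9α-O-isopropylidene derivative of the target | C=C(C)[C@@H]1C[C@]2(C)[C@@H](C)[C@H](OC(=O)/C=C\[C@@H](CC)OC(=O)/C(C)=C\C)CC[C@H]2[C@@H]3OC(C)(C)O[C@H]13 | intermediate
31 | 8α,9α-dihydroxy-10αH-eremophil-11-en-3α-yl (2Z,4R)-4-[(2Z)-2-methylbut-2-enoyloxy]hex-2-enoate (CNP0382739.1) | C=C(C)[C@@H]1C[C@]2(C)[C@@H](C)[C@H](OC(=O)/C=C\[C@@H](CC)OC(=O)/C(C)=C\C)CC[C@H]2[C@H](O)[C@@H]1O | target

## Step count and least certain steps

Total steps: 22. Longest linear sequence: 19 (steps 1–17, 21, 22); steps 18–20 form the side-chain branch.

Step 10 (Takai ethylidenation). Most likely failure: reductive opening or incomplete conversion of the allylic lactone by the low-valent titanium/zinc mixture, or hydrolysis and migration of the exocyclic double bond into the ring during isolation, because the product is a very electron-rich enol ether. Fallback: the same Z enol ether is built by cyclising an alkynol instead of olefinating a carbonyl. It sets out from 11. Reduction with i-Bu2AlH at −78 °C gives the lactol F1. Dimethyl (1-diazo-2-oxopropyl)phosphonate with K2CO3 in MeOH (Ohira–Bestmann homologation of the open hydroxy aldehyde) gives the terminal alkynol F2. Double deprotonation with n-BuLi and C-methylation with MeI gives the methyl alkynol F3. AuCl(PPh3)/AgOTf with K2CO3 then adds the hydroxyl across the alkyne in the anti sense (6-exo-dig), which places the methyl cis to oxygen. The fallback rejoins the route at 13.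

Step 11 (key step). Most likely failure: poor control at C4, because the boat delivers the 4α-methyl epimer and the base equilibration may stay near balance or even lean toward 14 while C10 is trigonal. A second risk is acid-catalysed drift of the enol ether double bond into the ring before the shift. Fallback: equilibration is replaced by a stereospecific variant with the other enol ether geometry. It sets out from 11 through the methyl alkynol F3 described under step 10. La[N(SiMe3)2]3-catalysed hydroalkoxylation in toluene (syn insertion of the alkyne into the La–O bond, then protonolysis) gives the E-ethylidene pyran F4. Its methyl lies on the tether side of the boat and is delivered to the β face of C4, so heating F4 should give the 4β ketone directly. The fallback rejoins the route at 15.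

Step 12 (allylic oxidation). Most likely failure: loss of site selectivity (hydrogen abstraction at C1 or at the doubly activated C7–H), or migration of the isopropenyl double bond into conjugation once the C8 ketone exists. Fallback: oxygen is introduced by an ene reaction instead of radical C–H abstraction. It sets out from 15. Photo-oxygenation (O2, tetraphenylporphyrin, light) should attack the trisubstituted alkene on the α face and give the tertiary allylic hydroperoxide F5. On standing in CHCl3 this undergoes the allylic (Schenck) shift to the secondary hydroperoxide F6. Ac2O/pyridine dehydrates F6 (Kornblum–DeLaMare). The fallback rejoins the route at 16.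

Step 13 (double reduction with silylation). Most likely failure: protonation of the C8 enolate by the added alcohol followed by over-reduction at C8, or incomplete reduction at C3, because one medium must reduce a ketone fully while sparing an enolate. Fallback: the two reductions are separated so that no external proton donor is present in the enone reduction. It sets out from 15. Li/NH3 with EtOH gives the equatorial dienol F7. The dirhodium/t-BuOOH oxidation of step 12 then gives the hydroxy enone F8. Li in NH3/THF, with the C3 hydroxyl as the only proton source, followed by Me3SiCl/Et3N silylates both oxygens. The fallback rejoins the route at 18.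

Step 20 (oxidative cleavage). Most likely failure: competing osmylation of the angelate alkene, or epimerisation and hydration of the α-acyloxy aldehyde during isolation. Fallback: the aldehyde is made by alcohol oxidation, so no alkene has to be cleaved. It sets out from 25. Opening with sodium 4-methoxybenzyl oxide at the CH2 terminus gives the mono-protected diol F9. The Yamaguchi conditions of step 19 with 27 give the angelate F10. DDQ removes the benzyl ether to give the primary alcohol F11, and Dess–Martin periodinane oxidises it. The fallback rejoins the route at 29.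

## Further compounds

F1 | step 10 | (7R,8aR)-5-methyl-7-(prop-1-en-2-yl)-3,4,6,7,8,8a-hexahydro-2H-chromen-2-ol (lactol, anomers) | OC1CCC2=C(C)C[C@@H](C(C)=C)C[C@H]2O1
F2 | step 10 | (1R,5R)-2-(but-3-yn-1-yl)-3-methyl-5-(prop-1-en-2-yl)cyclohex-2-en-1-ol | C#CCCC1=C(C)C[C@@H](C(C)=C)C[C@H]1O
F3 | step 10 | (1R,5R)-3-methyl-2-(pent-3-yn-1-yl)-5-(prop-1-en-2-yl)cyclohex-2-en-1-ol | CC#CCCC1=C(C)C[C@@H](C(C)=C)C[C@H]1O
F4 | step 11 | (2E,7R,8aR)-2-ethylidene-5-methyl-7-(prop-1-en-2-yl)-3,4,6,7,8,8a-hexahydro-2H-chromene | C/C=C1\CCC2=C(C)C[C@@H](C(C)=C)C[C@H]2O1
F5 | step 12 | 10α-hydroperoxyeremophila-8,11-dien-3-one (4β-Me, 5β-Me, 7α-isopropenyl) | C=C(C)[C@@H]1C[C@]2(C)[C@@H](C)C(=O)CC[C@@]2(OO)C=C1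
F6 | step 12 | 8α-hydroperoxyeremophila-9,11-dien-3-one (4β-Me, 5β-Me, 7α-isopropenyl) | C=C(C)[C@@H]1C[C@]2(C)[C@@H](C)C(=O)CCC2=C[C@@H]1OO
F7 | step 13 | eremophila-9,11-dien-3α-ol (4β-Me, 5β-Me, 7α-isopropenyl) | C=C(C)[C@@H]1C[C@]2(C)[C@@H](C)[C@H](O)CCC2=CC1
F8 | step 13 | 3α-hydroxyeremophila-9,11-dien-8-one (4β-Me, 5β-Me, 7α-isopropenyl) | C=C(C)[C@@H]1C[C@]2(C)[C@@H](C)[C@H](O)CCC2=CC1=O
F9 | step 20 | (2R)-1-[(4-methoxyphenyl)methoxy]butan-2-ol | CC[C@@H](O)COCc1ccc(OC)cc1
F10 | step 20 | (2R)-1-[(4-methoxyphenyl)methoxy]butan-2-yl (2Z)-2-methylbut-2-enoate | CC[C@@H](OC(=O)/C(C)=C\C)COCc1ccc(OC)cc1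
F11 | step 20 | (2R)-1-hydroxybutan-2-yl (2Z)-2-methylbut-2-enoate | CC[C@@H](OC(=O)/C(C)=C\C)CO
A1 | alternative 1 | 7,8-seco aldehyde: ring A cyclohexane with 3α-OTBS, 4β-Me, 5β-Me, the C9 (4-methoxybenzyloxy)acetaldehyde arm on C10 and the (Z)-2-methyl-4-(pinacolboryl)but-2-enyl arm on C5 | O=C[C@@H](OCc1ccc(OC)cc1)[C@@H]2CC[C@@H](O[Si](C)(C)C(C)(C)C)[C@H](C)[C@@]2(C)C/C=C(/C)CB3OC(C)(C)C(C)(C)O3
A2 | alternative 1 | 3-O-(tert-butyldimethylsilyl)-9-O-(4-methoxybenzyl)-eremophil-11-ene-3α,8α,9α-triol | C=C(C)[C@@H]1C[C@]2(C)[C@@H](C)[C@H](O[Si](C)(C)C(C)(C)C)CC[C@H]2[C@H](OCc3ccc(OC)cc3)[C@@H]1O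
A3 | alternative 2 | open-chain E-enal E-diene (C4=C5 enal, C10=C1–C2=C3 diene) with the 8,9-acetonide and the C7 isopropenyl group | O=C/C=C(\C)C[C@@H](C(C)=C)[C@H]1OC(C)(C)O[C@H]1/C=C/C=C
A4 | alternative 2 | trans-fused octal-1-ene with 4β-formyl, 5β-methyl, 7α-isopropenyl and the 8α,9α-acetonide | C=C(C)[C@@H]1C[C@]2(C)[C@@H](C=O)CC=C[C@H]2[C@@H]3OC(C)(C)O[C@H]13
A5 | alternative 3 | 3,3-dimethoxy-5,6-dimethyl-2-vinylbicyclo[2.2.2]oct-5-en-2-ol (vinyl syn to the C5=C6 bridge) | C=C[C@@]1(O)[C@@H]2CC[C@@H](C(C)=C2C)C1(OC)OC
A6 | alternative 3 | cis-fused 9,9-dimethoxy-4,5-dimethyloctal-3-en-8-one (eremophilane locants) | CC1=CCC[C@H]2[C@]1(C)CCC(=O)C2(OC)OC
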